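At early times Sunday's flask looks dead: target reads 0% at 0.333 d and 3.1% at 0.500 d. Then it jumps to 42.7% at 0.833 d. Friday's run, at 31 °C, also waits and then jumps.

| flask | starting material | reagent | temperature | remark | time |
|---|---|---|---|---|---|
| Sunday's | 0.10 M | 0.060 M | 25 °C | the very flask that is asked about, followed so far |  |
| Friday's | 0.050 M | 0.060 M | 31 °C | run made earlier |  |
| flask | 0.10 M | 0.0600 M | 25 °C |  | 4.0 d |

Sunday's run (percent of the starting material charged)

| time / d | target / % |
|---|---|
| 0.333 | 0 |
| 0.500 | 3.1 |
| 0.833 | 42.7 |
| 1.67 | 56.4 |
| 2.50 | 55.2 |
| 4.00 | 53.4 |

Friday's run (percent of the starting material charged)

| time / h | target / % |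
|---|---|
| 3.00 | 0.6 |
| 5.00 | 0.8 |
| 8.00 | 0 |
| 15.0 | 8.4 |
| 25.0 | 70.8 |
| 40.0 | 94.3 |

(scatter of a reading: 1 percentage point)

- east: change nothing and wait 50 h more
- north: at 4.0 d add reagent, 100% of the amount charged, then wait 50 h
- south-west: at 4.0 d take out 90% of the target then present, then wait 50 h
- north-east: at 4.0 d raise the temperature by 20 K, then wait 50 h

- a species is counted by the starting material in it: one side product counts as two
- what is taken out of target is counted as made
- steps that have been proposed: starting material + reagent + target -> 2 target; starting material + reagent -> target; starting material + target -> side product
- additions bring no volume worth counting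

1. target, in percent of the starting material first charged, at 4.0 d
2. the remedy with the largest gain of target, or "none" below 2 percentage points (east / north / south-west / north-east / none)
3. target present, with what was taken out counted in, in percent of the starting material first charged, after south-west
4. target present, with what was taken out counted in, in percent of the starting material first charged, after north-east

What follows the jump in Sunday's flask is the slow part to watch. Reagent is the limiting reagent there, 0.0600 M against 0.10 M of starting material. One reagent makes one target, so the cap is 60.0%.

Two chemists dispute the tail of Sunday's flask. The first freezes target. His last readings fall by 3 percentage points, just 2.12 standard deviations of a difference. So he takes their mean, 55.0%, and expects waiting to change nothing.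

The second freezes the surplus of starting material, 0.0400 M, which meets target in the proposed step to side product. With that frozen, target falls by a fixed fraction each day (pseudo-first-order). I reckon this for him from the cap, placed at 0.833 d, down to the last reading. That gives 0.0368 d⁻¹, the sink rate, the fraction of target lost per day. It is a reading, with the scatter of the last reading and my placing of the cap in it. Waiting 50 h then costs 3.9 points, and my figure for east is 49.5%. The forecast's differs: 50.6 %.

The forecast takes the second side, on the ground that “leftover starting material (about 33 %) eats target”. It gives 53.6% now, north as best, 53.3% after south-west and 39% after north-east.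

The simulation gives 52.8% now, north as best with a gain of 32 points, 52.4% after south-west and 40.4% after north-east.

    starting material + reagent + target → 2 target (k = 0.0300 M⁻² s⁻¹, Ea = 57.0 kJ mol⁻¹)
    starting material + reagent → target (k = 4.50 × 10⁻⁸ M⁻¹ s⁻¹, Ea = 99.0 kJ mol⁻¹)
    starting material + target → side product (k = 1.20 × 10⁻⁵ M⁻¹ s⁻¹, Ea = 62.0 kJ mol⁻¹)
    (constants at 25 °C)

East loses 3.4 points, so target does sink, and the second chemist wins. The sink rate on the simulated 52.8% gives a loss of 3.9 points. The first chemist's region is south-west: with 90% of the target taken out, the count falls by 0.36 points, below the 2 points margin. The neighbour charged with 0.060 M of starting material has a surplus of 0 M. The sink rate scaled to that surplus is 0 d⁻¹, and its cap is 100%. That neighbour ends with 92.9% target, 5.1% of its reagent unused and still 3.97% side product, against 14.4% in the flask.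

The numbers in the tables were computed on assumed constants; noise was put on by code.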